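**Strategy.** The route rests on making ring A (the benzoate ring; C1 bears CO2Me, C6 the ketone chain) from a furan. The ketone oxygen and the ester carbon are tied up as the pyran of an isochroman, whose benzene ring is disconnected to a 4-methylfurfuryl ether of a homopropargylic alcohol. One gold-catalysed furan–yne isomerisation forms the C1–C6 and C4–C5 bonds, closes the benzene and pyran rings and turns the furan oxygen into the C5 hydroxyl, exploiting the fact that ring A has this hydroxyl between chain-bearing C6 and unsubstituted C4, meta to the C3 methyl. The precursor is the racemic (4-methylfuran-2-yl)methyl ether of 1-arylpent-4-yn-2-ol, ring B complete.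

Key step: step 11

Remark: in furan–yne phenol syntheses the furan oxygen is delivered to the former alkyne terminus, between the alkyne-side ring-fusion carbon and the former furan C5; a 5-methylfuran joined through C2 to the C4 side of the pyran would therefore give the 8-hydroxy-7-methyl isochroman, so the furan is placed on the C1 side as a 4-methylfurfuryl ether and the alkyne on the C4 side, which forms the same ring-fusion bond and the same two rings and gives the required 7-methylisochroman-5-ol.

Abbreviation: Ar = 3-chloro-2,4-dimethoxy-6-(methoxymethoxy)phenyl (ring B with its phenol as the MOM ether).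

**Step 1**
Reactants: 1 2-chloro-1,3-dimethoxybenzene
Product: 3 4-chloro-3,5-dimethoxyphenol, via aryl pinacol boronate 2 (not isolated)
Conditions: [Ir(OMe)(cod)]2 (1.5 mol %), 4,4'-di-tert-butyl-2,2'-bipyridine (3 mol %), B2pin2 (1.0 equiv), THF, 80 °C; then 2KHSO5·KHSO4·K2SO4, acetone/H2O, 23 °C
Reagents that add atoms: bis(pinacolato)diboron, CC1(C)OB(OC1(C)C)B1OC(C)(C)C(C)(C)O1 (boryl group of 2); potassium peroxymonosulfate, [K+].[O-]S(=O)(=O)OO (phenol oxygen of 3)
Why: Iridium-catalysed C–H borylation is sterically governed and should go only to C5, the one ring C–H with no ortho substituent, and the C–B bond of 2 is then oxidised in the same flask to the phenol at that position.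

**Step 2**
Reactants: 3 4-chloro-3,5-dimethoxyphenol; 4 allyl bromide
Product: 5 2-chloro-1,3-dimethoxy-5-(prop-2-en-1-yloxy)benzene
Conditions: K2CO3, acetone, reflux
Reagents that add atoms: none
Why: Williamson ether synthesis of a phenoxide with a reactive allylic bromide.

**Step 3**
Reactants: 5 2-chloro-1,3-dimethoxy-5-(prop-2-en-1-yloxy)benzene
Product: 6 4-chloro-3,5-dimethoxy-2-(prop-2-en-1-yl)phenol
Conditions: N,N-diethylaniline, 190 °C
Reagents that add atoms: none
Why: Aromatic Claisen rearrangement, a [3,3]-sigmatropic shift to either of the two equivalent free ortho positions followed by tautomerisation, the para position being blocked by chlorine.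

**Step 4**
Reactants: 6 4-chloro-3,5-dimethoxy-2-(prop-2-en-1-yl)phenol
Product: 7 2-chloro-1,3-dimethoxy-5-(methoxymethoxy)-4-(prop-2-en-1-yl)benzene
Conditions: MOMCl, i-Pr2NEt, CH2Cl2, 0 → 23 °C
Reagents that add atoms: chloromethyl methyl ether, COCCl
Why: MOM ether formation masks the phenol so that it cannot open the epoxide made next and survives the basic, gold and oxidative steps.

**Step 5**
Reactants: 7 2-chloro-1,3-dimethoxy-5-(methoxymethoxy)-4-(prop-2-en-1-yl)benzene
Product: 8 racemic 2-(Ar-methyl)oxirane
Conditions: mCPBA, NaHCO3, CH2Cl2, 0 → 23 °C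
Reagents that add atoms: 3-chloroperbenzoic acid, OOC(=O)c1cccc(Cl)c1
Why: Prilezhaev epoxidation of the terminal alkene; the new stereocentre forms as a racemate, which is acceptable because this carbon ends as the ketone.

**Step 6**
Reactants: 8 racemic 2-(Ar-methyl)oxirane
Product: 9 racemic 1-Ar-pent-4-yn-2-ol
Conditions: LiC≡CH·H2NCH2CH2NH2 (2.5 equiv), DMSO, 23 °C; H2O
Reagents that add atoms: lithium acetylide–ethylenediamine complex, [Li+].[C-]#C.NCCN
Why: SN2 opening of the monosubstituted epoxide at its terminal carbon by acetylide should give the homopropargylic alcohol.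

**Step 7**
Reactants: 10 4-bromofuran-2-carbaldehyde
Product: 11 4-methylfuran-2-carbaldehyde
Conditions: trimethylboroxine, Pd(dppf)Cl2 (3 mol %), K2CO3, 1,4-dioxane/H2O, 90 °C
Reagents that add atoms: trimethylboroxine, CB1OB(C)OB(C)O1
Why: Suzuki–Miyaura methylation of a heteroaryl bromide, which tolerates the aldehyde.

**Step 8**
Reactants: 11 4-methylfuran-2-carbaldehyde
Product: 12 (4-methylfuran-2-yl)methanol
Conditions: NaBH4, MeOH, 0 °C
Reagents that add atoms: none
Why: Hydride reduction of an aldehyde to the primary alcohol.

**Step 9**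
Reactants: 12 (4-methylfuran-2-yl)methanol
Product: 13 2-(bromomethyl)-4-methylfuran
Conditions: PBr3 (0.4 equiv), Et2O, −10 → 0 °C; cold NaHCO3 wash, dried solution used at once
Reagents that add atoms: phosphorus tribromide, BrP(Br)Br
Why: Bromination of a primary furfuryl alcohol through its phosphite ester; the labile bromide is kept cold in solution and used immediately.

**Step 10**
Reactants: 9 racemic 1-Ar-pent-4-yn-2-ol; 13 2-(bromomethyl)-4-methylfuran
Product: 14 racemic 2-{[(1-Ar-pent-4-yn-2-yl)oxy]methyl}-4-methylfuran
Conditions: NaH (1.1 equiv), THF, 0 °C; then 13 in Et2O (1.5 equiv), n-Bu4NI (5 mol %), 0 → 23 °C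
Reagents that add atoms: none
Why: Williamson ether synthesis of the secondary sodium alkoxide with a highly reactive furfuryl bromide, with THF and one equivalent of base leaving the terminal alkyne untouched.

**Step 11**
Reactants: 14 racemic 2-{[(1-Ar-pent-4-yn-2-yl)oxy]methyl}-4-methylfuran
Product: 16 racemic 3-(Ar-methyl)-7-methyl-3,4-dihydro-1H-isochromen-5-ol, via benzene oxide 15 (not isolated)
Conditions: Ph3PAuNTf2 (5 mol %), CH2Cl2, 23 °C
Reagents that add atoms: none
Why: Cationic gold activates the terminal alkyne, furan C2 attacks its inner carbon, the resulting cyclopropyl gold carbenoid opens with cleavage of the furan C2–O bond to a (Z)-dienal carbenoid, and attack of the aldehyde oxygen on the carbenoid carbon with loss of gold gives an oxepine whose valence tautomer, benzene oxide 15, opens with a 1,2-hydride shift and enolises to phenol 16. The closest known reaction type is the gold-catalysed furan–yne phenol synthesis, known for furfuryl homopropargyl ethers and applied here to a more substituted member of that class. The pyran ring closes in the first C–C bond formation, a 6-exo-dig attack of furan C2 on the alkyne (isochroman bond C4a–C8a, ring A C6–C1), and the benzene ring closes in the 6π electrocyclisation of the oxepine to 15 (isochroman bond C5–C6, ring A C5–C4), the furan oxygen being handed to the former alkyne terminus (ring A C5). No lasting stereocentre is created: the carbinol carbon is racemic and is oxidised later, and the two epoxide carbons of 15 become aromatic. Chemoselectivity for the furan over electron-rich ring B is secured because the only free position of ring B is meta to the tether and cannot reach the alkyne, and the 6-exo mode is fixed by the four-atom tether. The one open point is the direction in which 15 opens: cleavage of the C6–O bond, the usual course for furans with hydrogen at C5, leaves oxygen on C5 as required, whereas the neighbouring C7 methyl could assist the other C–O cleavage and divert material to the 6-hydroxy isomer.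

**Step 12**
Reactants: 16 racemic 3-(Ar-methyl)-7-methyl-3,4-dihydro-1H-isochromen-5-ol
Product: 17 racemic 3-(Ar-methyl)-5-(methoxymethoxy)-7-methyl-3,4-dihydro-1H-isochromene
Conditions: MOMCl, i-Pr2NEt, CH2Cl2, 0 → 40 °C
Reagents that add atoms: chloromethyl methyl ether, COCCl
Why: MOM ether formation on the ring A phenol matches ring B, so that neither phenol interferes with oxidation or carboxylate methylation and both acetals fall together at the end.

**Step 13**
Reactants: 17 racemic 3-(Ar-methyl)-5-(methoxymethoxy)-7-methyl-3,4-dihydro-1H-isochromene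
Product: 18 racemic 3-(Ar-methyl)-5-(methoxymethoxy)-7-methyl-3,4-dihydro-1H-isochromen-1-one
Conditions: KMnO4/CuSO4·5H2O, CH2Cl2, 23 °C
Reagents that add atoms: potassium permanganate, [K+].[O-][Mn](=O)(=O)=O
Why: Heterogeneous permanganate oxidation of a cyclic benzylic ether to the lactone should occur at C1, whose C–H bonds are activated by both the arene and the ring oxygen, whereas C4 lacks the oxygen and the methylene on ring B is twisted out of conjugation by its two ortho substituents; the neutral medium spares the MOM acetals.

**Step 14**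
Reactants: 18 racemic 3-(Ar-methyl)-5-(methoxymethoxy)-7-methyl-3,4-dihydro-1H-isochromen-1-one
Product: 20 racemic methyl 2-(3-Ar-2-hydroxypropyl)-3-(methoxymethoxy)-5-methylbenzoate, via potassium hydroxy carboxylate 19 (not isolated)
Conditions: KOH (1.05 equiv), MeOH/H2O, 50 °C; evaporate; MeI (3 equiv), DMF, 0 → 23 °C; crude product taken on at once
Reagents that add atoms: potassium hydroxide, [K+].[OH-]; iodomethane, CI
Why: Saponification of the δ-lactone followed by SN2 O-methylation of the carboxylate, conditions under which the neutral secondary alcohol is not alkylated and 20 can be carried forward before it closes back to 18.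

**Step 15**
Reactants: 20 racemic methyl 2-(3-Ar-2-hydroxypropyl)-3-(methoxymethoxy)-5-methylbenzoate
Product: 21 methyl 2-(3-Ar-2-oxopropyl)-3-(methoxymethoxy)-5-methylbenzoate
Conditions: Dess–Martin periodinane, NaHCO3, CH2Cl2, 0 → 23 °C
Reagents that add atoms: none
Why: Dess–Martin oxidation of the secondary alcohol under buffered conditions removes the hydroxyl that could relactonise and leaves ester, acetals and aryl chloride untouched.

**Step 16**
Reactants: 21 methyl 2-(3-Ar-2-oxopropyl)-3-(methoxymethoxy)-5-methylbenzoate
Product: 22 methyl 2-[3-(3-chloro-6-hydroxy-2,4-dimethoxyphenyl)-2-oxopropyl]-3-hydroxy-5-methylbenzoate (target)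
Conditions: HCl (1.25 M in MeOH), 0 → 23 °C; aqueous NaHCO3 work-up
Reagents that add atoms: none
Why: Acid-catalysed transacetalisation to methanol cleaves both aryl MOM ethers while the methyl ester and ketone persist, the reaction being kept cold and short to avoid cyclodehydration of the ortho-hydroxybenzyl ketone.

**Compound list**

1 | 2-chloro-1,3-dimethoxybenzene | COc1cccc(OC)c1Cl | starting material
2 | 2-(4-chloro-3,5-dimethoxyphenyl)-4,4,5,5-tetramethyl-1,3,2-dioxaborolane | COc1cc(B2OC(C)(C)C(C)(C)O2)cc(OC)c1Cl | intermediate
3 | 4-chloro-3,5-dimethoxyphenol | COc1cc(O)cc(OC)c1Cl | intermediate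
4 | allyl bromide | C=CCBr | starting material
5 | 2-chloro-1,3-dimethoxy-5-(prop-2-en-1-yloxy)benzene | C=CCOc1cc(OC)c(Cl)c(OC)c1 | intermediate
6 | 4-chloro-3,5-dimethoxy-2-(prop-2-en-1-yl)phenol | C=CCc1c(O)cc(OC)c(Cl)c1OC | intermediate
7 | 2-chloro-1,3-dimethoxy-5-(methoxymethoxy)-4-(prop-2-en-1-yl)benzene | C=CCc1c(OCOC)cc(OC)c(Cl)c1OC | intermediate
8 | racemic 2-{[3-chloro-2,4-dimethoxy-6-(methoxymethoxy)phenyl]methyl}oxirane | COCOc1cc(OC)c(Cl)c(OC)c1CC1CO1 | intermediate
9 | racemic 1-[3-chloro-2,4-dimethoxy-6-(methoxymethoxy)phenyl]pent-4-yn-2-ol | C#CCC(O)Cc1c(OCOC)cc(OC)c(Cl)c1OC | intermediate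
10 | 4-bromofuran-2-carbaldehyde | O=Cc1cc(Br)co1 | starting material
11 | 4-methylfuran-2-carbaldehyde | Cc1coc(C=O)c1 | intermediate
12 | (4-methylfuran-2-yl)methanol | Cc1coc(CO)c1 | intermediate
13 | 2-(bromomethyl)-4-methylfuran | Cc1coc(CBr)c1 | intermediate
14 | racemic 2-[({1-[3-chloro-2,4-dimethoxy-6-(methoxymethoxy)phenyl]pent-4-yn-2-yl}oxy)methyl]-4-methylfuran | C#CCC(OCc1cc(C)co1)Cc1c(OCOC)cc(OC)c(Cl)c1OC | intermediate
15 | 5,6-epoxy-3-(Ar-methyl)-7-methyl-3,4,5,6-tetrahydro-1H-isochromene (benzene oxide, in equilibrium with its oxepine; diastereomer mixture) | CC1=CC2=C(CC(Cc3c(OCOC)cc(OC)c(Cl)c3OC)OC2)C2OC12 | intermediate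
16 | racemic 3-{[3-chloro-2,4-dimethoxy-6-(methoxymethoxy)phenyl]methyl}-7-methyl-3,4-dihydro-1H-isochromen-5-ol | Cc1cc(O)c2c(c1)COC(Cc1c(OCOC)cc(OC)c(Cl)c1OC)C2 | intermediate
17 | racemic 3-{[3-chloro-2,4-dimethoxy-6-(methoxymethoxy)phenyl]methyl}-5-(methoxymethoxy)-7-methyl-3,4-dihydro-1H-isochromene | COCOc1cc(C)cc2c1CC(Cc1c(OCOC)cc(OC)c(Cl)c1OC)OC2 | intermediate
18 | racemic 3-{[3-chloro-2,4-dimethoxy-6-(methoxymethoxy)phenyl]methyl}-5-(methoxymethoxy)-7-methyl-3,4-dihydro-1H-isochromen-1-one | COCOc1cc(C)cc2c1CC(Cc1c(OCOC)cc(OC)c(Cl)c1OC)OC2=O | intermediate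
19 | potassium racemic 2-{3-[3-chloro-2,4-dimethoxy-6-(methoxymethoxy)phenyl]-2-hydroxypropyl}-3-(methoxymethoxy)-5-methylbenzoate | [K+].[O-]C(=O)c1cc(C)cc(OCOC)c1CC(O)Cc1c(OCOC)cc(OC)c(Cl)c1OC | intermediate
20 | racemic methyl 2-{3-[3-chloro-2,4-dimethoxy-6-(methoxymethoxy)phenyl]-2-hydroxypropyl}-3-(methoxymethoxy)-5-methylbenzoate | COC(=O)c1cc(C)cc(OCOC)c1CC(O)Cc1c(OCOC)cc(OC)c(Cl)c1OC | intermediate
21 | methyl 2-{3-[3-chloro-2,4-dimethoxy-6-(methoxymethoxy)phenyl]-2-oxopropyl}-3-(methoxymethoxy)-5-methylbenzoate | COC(=O)c1cc(C)cc(OCOC)c1CC(=O)Cc1c(OCOC)cc(OC)c(Cl)c1OC | intermediate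
22 | methyl 2-[3-(3-chloro-6-hydroxy-2,4-dimethoxyphenyl)-2-oxopropyl]-3-hydroxy-5-methylbenzoate | COC(=O)c1cc(C)cc(O)c1CC(=O)Cc1c(O)cc(OC)c(Cl)c1OC | target

**Count.** Total steps: 16. Longest linear sequence: 13 steps (steps 1–6 and 10–16); steps 7–9 form the short furan branch.

**Steps most likely to fail**

Step 11. The benzene oxide may open in the other direction so that the phenol oxygen ends on C6, or the six-membered ring may close so slowly that the furan degrades first. Fallback: ring A is brought in as a preformed arene by directed ortho-metalation instead of being built. 3-Hydroxy-5-methylbenzoic acid F1 is converted with 1,1'-carbonyldiimidazole and diethylamine into N,N-diethyl-3-hydroxy-5-methylbenzamide F2 and then with MOMCl and i-Pr2NEt into N,N-diethyl-3-(methoxymethoxy)-5-methylbenzamide F3. s-BuLi/TMEDA in THF at −78 °C should lithiate the position between the amide and the MOM ether to give N,N-diethyl-2-lithio-3-(methoxymethoxy)-5-methylbenzamide F4, which with BF3·OEt2 opens epoxide 8 at its terminal carbon to give racemic N,N-diethyl-2-(3-Ar-2-hydroxypropyl)-3-(methoxymethoxy)-5-methylbenzamide F5. Warming F5 with p-toluenesulfonic acid in toluene should close the lactone with loss of diethylamine; a MOM group lost in this operation would be put back with MOMCl. The fallback sets out from 8 and comes back at 18, so it also bypasses steps 12 and 13.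

Step 14. The hydroxy ester may close back to the lactone during methylation, work-up or the wait before the oxidant is added. Fallback: the order of events is reversed so that no hydroxy ester is ever formed. The potassium salt 19 obtained from 18 with KOH is freed from solvent and oxidised as the salt with 2-iodoxybenzoic acid in DMSO to potassium 2-(3-Ar-2-oxopropyl)-3-(methoxymethoxy)-5-methylbenzoate F6, which cannot lactonise. MeI is then added to the same solution to give the keto ester. The fallback sets out from 18 and comes back at 21.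

Step 10. The furfuryl bromide may polymerise faster than it alkylates the secondary alkoxide, or the alkyne may be deprotonated and alkylated at carbon. Fallback: the C–O bond is made by reductive etherification of an aldehyde instead of by displacement of a halide. Alcohol 9 is silylated (Me3SiCl, imidazole) to racemic trimethyl[(1-Ar-pent-4-yn-2-yl)oxy]silane F7, which with aldehyde 11 and Et3SiH under catalysis by FeCl3 in MeNO2 at 0 °C should give the furfuryl ether; the Lewis acid would have to be kept catalytic and cold for the MOM ether to survive. The fallback sets out from 9 and 11 and comes back at 14, and makes steps 8 and 9 unnecessary.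

**Further compounds**

F1 | step 11 | 3-hydroxy-5-methylbenzoic acid | Cc1cc(O)cc(C(=O)O)c1
F2 | step 11 | N,N-diethyl-3-hydroxy-5-methylbenzamide | CCN(CC)C(=O)c1cc(C)cc(O)c1
F3 | step 11 | N,N-diethyl-3-(methoxymethoxy)-5-methylbenzamide | CCN(CC)C(=O)c1cc(C)cc(OCOC)c1
F4 | step 11 | N,N-diethyl-2-lithio-3-(methoxymethoxy)-5-methylbenzamide | [Li]c1c(OCOC)cc(C)cc1C(=O)N(CC)CC
F5 | step 11 | racemic N,N-diethyl-2-{3-[3-chloro-2,4-dimethoxy-6-(methoxymethoxy)phenyl]-2-hydroxypropyl}-3-(methoxymethoxy)-5-methylbenzamide | CCN(CC)C(=O)c1cc(C)cc(OCOC)c1CC(O)Cc1c(OCOC)cc(OC)c(Cl)c1OC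
F6 | step 14 | potassium 2-{3-[3-chloro-2,4-dimethoxy-6-(methoxymethoxy)phenyl]-2-oxopropyl}-3-(methoxymethoxy)-5-methylbenzoate | [K+].[O-]C(=O)c1cc(C)cc(OCOC)c1CC(=O)Cc1c(OCOC)cc(OC)c(Cl)c1OC
F7 | step 10 | racemic ({1-[3-chloro-2,4-dimethoxy-6-(methoxymethoxy)phenyl]pent-4-yn-2-yl}oxy)trimethylsilane | C#CCC(O[Si](C)(C)C)Cc1c(OCOC)cc(OC)c(Cl)c1OC
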